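The numbers in the tables are calculated for an exercise; noise was put on by code.

At early times in Sunday's closed flask I kept a ledger of the starting material, in percent of the charge. At 0.125 d it read 49.7% starting material and 23.9% target, so 26.4% had gone somewhere I could not read. The books closed by 2.50 d, with 0% starting material and 44.8% target; Monday's closed with 0% and 44.8%, Saturday's with 0.2% and 43.3%.

| setting | Sunday's | Monday's | Saturday's | eta | beta | gamma | theta |
|---|---|---|---|---|---|---|---|
| starting material | 0.17 M | 0.24 M | 0.37 M | 0.17 M (fed, over 2.00 d) | 0.17 M | 0.17 M | 0.17 M |
| free catalyst | 2.9 mM | 2.9 mM | 2.9 mM | 2.9 mM | 2.9 mM | 2.9 mM | 2.9 mM |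
| remark | run made earlier | run made earlier | run made earlier | a stirred flask in which starting material is dosed at a steady rate over 2.00 d without added volume, worked up at 2.5 d | everything together in a closed stirred flask, run for 2.5 d | one stirred flow tank at steady state, fed with the mixture as stated, mean residence time 2.5 d | a single well-mixed tank run continuously and read at steady state, 25.0 d in it on average |
| time |  |  |  | 2.5 d | 2.5 d |  |  |

| run | time / d | target / % | starting material / % |
|---|---|---|---|
| Sunday's | 0.125 | 23.9 | 49.7 |
| Sunday's | 0.417 | 40.3 | 10.8 |
| Sunday's | 0.625 | 43.5 | 3.2 |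
| Sunday's | 1.04 | 44.5 | 1.2 |
| Sunday's | 1.67 | 44.5 | 1.0 |
| Sunday's | 2.08 | 46.5 | 0 |
| Sunday's | 2.50 | 44.8 | 0 |
| Monday's | 0.208 | 31.9 | 32.4 |
| Monday's | 0.333 | 36.8 | 17.5 |
| Monday's | 0.500 | 42.2 | 7.3 |
| Monday's | 0.625 | 44.2 | 5.0 |
| Monday's | 1.04 | 44.5 | 0.9 |
| Monday's | 1.67 | 46.0 | 0.4 |
| Monday's | 2.50 | 44.8 | 0 |
| Saturday's | 0.333 | 38.1 | 17.5 |
| Saturday's | 0.625 | 41.9 | 4.1 |
| Saturday's | 1.04 | 42.4 | 1.8 |
| Saturday's | 1.25 | 42.4 | 0 |
| Saturday's | 1.67 | 45.8 | 0 |
| Saturday's | 2.00 | 44.2 | 1.7 |
| Saturday's | 2.50 | 43.3 | 0.2 |

(scatter of a reading: 1 percentage point)

- the stated concentrations are those of everything mixed, before any reaction; amounts are the same in each set-up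
- the numbers in the tables scatter with a standard deviation of 1 percentage point
- the feed brings no volume worth counting
- the earlier runs were made in a closed, stirred flask

- the set-up with the highest amount of target at the outlet or at the end, in percent of the starting material put in ("none" if the first two lie within 2 percentage points) (eta / beta / gamma / theta / none)
- amount of target at the outlet or at the end, in percent of the starting material put in, eta
- amount of target at the outlet or at the end, in percent of the starting material put in, beta
- amount of target at the outlet or at the end, in percent of the starting material put in, gamma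
- amount of target at the outlet or at the end, in percent of the starting material put in, theta

A molecule leaving the starting material meets a fork, and the mean closing entry gave 44.3%. I called this the fork share, the part of the consumed starting material that ends as target; it is the usual selectivity. Sunday's early entry gives 47.5%, higher, but each reading scatters by 1 percentage point, so I could not separate the two. Sunday's 10.8% at 0.417 d gave a loss constant of 5.34 d⁻¹.

A tank adds an earlier fork: a molecule there either reacts or flows out, and it stays unreacted with the chance one over one plus constant times residence time. For gamma, at 2.5 d, I reckoned 6.97% unreacted, so 41.2% target. For theta, at 25.0 d, I reckoned 0.744% unreacted, so 44.0% target.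

The forecast gave 44.7% for eta, 45% for beta, 41.9% for gamma and 44.6% for theta, with best none; its figures for gamma and theta are close to mine but not equal to them. It held: “Concentration, and hence the mode of feeding, should not change selectivity”.

The best set-up was beta, with 44.5% target, against 40.8% in eta, 28.2% in gamma and 13.0% in theta.

    starting material + free catalyst → free catalyst + target (k = 37.0 L mol⁻¹ h⁻¹)
    free catalyst + target → spent catalyst (k = 0.320 L mol⁻¹ h⁻¹)
    starting material → side product (k = 0.120 h⁻¹)

In beta, free catalyst stood at 25.6% of its charge at 2.50 d, and spent catalyst at 74.4%. Gamma kept 8.66% starting material, so its fork share was 30.9%; theta kept 1.17%, so its share was 13.2%, both lower than the 44.3% read from the earlier runs. The neighbour of beta, charged with 0.0049 M free catalyst, ended with 0% starting material and a fork share of 56.4%.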